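The two decahydro-1-benzoxepine halves differ only at the acetoxy carbon C-7 (S on the right, R on the left) and are therefore closed differently. The right-hand cyclohexane is closed at C-6–C-7 by a samarium diiodide ketyl–olefin cyclisation, which exploits the 1,2-relation of the tertiary carbinol C-7 and the methine C-6: the precursor is a trans-2,3-disubstituted oxepane carrying a 3-oxobutyl chain and an (E)-acrylate, and one operation gives the ring, both stereocentres and a two-carbon ester arm. That arm is condensed with diepoxy-geranylacetone; a silyl-triflate epoxide cascade and equatorial methyl addition then build the 7R half.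

Key step: step 7

Remarks on the chemistry:
- Bicycle locants follow 1-benzoxepine numbering: O-1, C-2 (gem-dimethyl), C-3, C-5a (angular methyl), C-6 (methine carrying the ethylene bridge), C-7 (carbinol carbon), C-9a (ether methine). "Right half" is the 7S unit, "left half" the 7R unit.
- Neryl acetate, 4-oxopentanal, geranylacetone, (R)-TRIP and the L-fructose-derived Shi ketone are taken as commercially available.
- The sense of induction of (R)-TRIP is assigned by analogy with simple allyl- and crotylborations; the antipodal acid would be used if it proved opposite.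
- The C-3 silyloxy centres are auxiliary and are erased in step 17.

Step 1
Reactants: 1 neryl acetate
Product: 2 (Z)-neryl pinacol boronate
Conditions: B2pin2, Ni(cod)2 (5 mol%), PCy3 (5 mol%), EtOAc, 60 °C
Reagents that add atoms: bis(pinacolato)diboron, CC1(C)OB(OC1(C)C)B1OC(C)(C)C(C)(C)O1
Why: Nickel-catalysed borylation of an allylic acetate goes through a π-allyl nickel species that is borylated at the primary terminus, and since E/Z scrambling would need a σ-allyl at the fully substituted carbon the (Z)-geometry should be kept.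

Step 2
Reactants: 2 (Z)-neryl pinacol boronate; 3 4-oxopentanal
Product: 4 (5S,6S)-6-ethenyl-5-hydroxy-6,10-dimethylundec-9-en-2-one
Conditions: (R)-TRIP (5 mol%), 4 Å MS, toluene, −30 °C; aq. NaHCO3 work-up
Reagents that add atoms: none
Why: Chiral phosphoric acid-catalysed allylboration through a closed chair reacts at the aldehyde and not the ketone, the (Z)-geometry places the homoprenyl chain syn to the hydroxyl at the new quaternary centre, and the catalyst selects the aldehyde face to give 5S,6S.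

Step 3
Reactants: 4 homoallylic alcohol
Product: 5 (5S,6S)-8-[(2S)-3,3-dimethyloxiran-2-yl]-6-ethenyl-5-hydroxy-6-methyloctan-2-one
Conditions: L-fructose-derived Shi ketone (30 mol%), Oxone, K2CO3, Bu4NHSO4, MeCN–DMM/aq. borate buffer (pH 10.5), 0 °C
Reagents that add atoms: potassium peroxymonosulfate (Oxone), OOS(=O)(=O)[O-].[K+]
Why: Shi asymmetric epoxidation with the chiral dioxirane attacks only the electron-rich trisubstituted alkene (vinyl group and ketone are left) through the spiro transition state that should give the (S)-epoxide.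

Step 4
Reactants: 5 epoxy alcohol
Product: 6 4-[(2S,3S,6S)-6-(tert-butyldimethylsilyloxy)-3-ethenyl-3,7,7-trimethyloxepan-2-yl]butan-2-one
Conditions: TBSOTf (1.5 equiv), 2,6-di-tert-butyl-4-methylpyridine, CH2Cl2, −78 °C
Reagents that add atoms: tert-butyldimethylsilyl triflate, CC(C)(C)[Si](C)(C)OS(=O)(=O)C(F)(F)F
Why: In this Lewis-acid-promoted endo-selective epoxide-opening etherification, O-silylation gives the trisubstituted epoxide cationic character at CMe2, so the hindered C-5 hydroxyl should add there (7-endo, Markovnikov) while the silyl group stays on the former epoxide oxygen, whose carbon keeps its S configuration.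

Step 5
Reactants: 6 vinyl oxepane
Product: 8 (2S,3R,6S)-6-(tert-butyldimethylsilyloxy)-3,7,7-trimethyl-2-(3-oxobutyl)oxepane-3-carbaldehyde, via secondary ozonide 7 (not isolated)
Conditions: O3, CH2Cl2, −78 °C; then PPh3, −78 °C to rt
Reagents that add atoms: ozone, [O-][O+]=O
Why: Ozonolysis with reductive work-up cleaves the only remaining alkene, the vinyl group, to the neopentyl aldehyde without touching the ketone, the silyl ether or the stereocentres.

Step 6
Reactants: 8 keto aldehyde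
Product: 9 ethyl (2E)-3-[(2S,3S,6S)-6-(tert-butyldimethylsilyloxy)-3,7,7-trimethyl-2-(3-oxobutyl)oxepan-3-yl]prop-2-enoate
Conditions: Ph3P=CHCO2Et, toluene, 90 °C
Reagents that add atoms: (carbethoxymethylene)triphenylphosphorane, CCOC(=O)C=P(c1ccccc1)(c1ccccc1)c1ccccc1
Why: Wittig olefination with a stabilised ylide under neutral conditions reacts only at the aldehyde (no base-induced aldol reaction of the keto aldehyde) and should give the (E)-enoate.

Step 7
Reactants: 9 keto enoate
Product: 10 ethyl 2-[(3S,5aS,6S,7S,9aS)-3-(tert-butyldimethylsilyloxy)-7-hydroxy-2,2,5a,7-tetramethyldecahydro-1-benzoxepin-6-yl]acetate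
Conditions: SmI2 (2.5 equiv), MeOH (5 equiv), THF, 0 °C
Reagents that add atoms: none
Why: SmI2 reduces the methyl ketone to a samarium ketyl, which adds to the enoate β-carbon (the future C-6), and a second electron plus methanol give the ester; this is the ketyl–olefin reductive cyclisation known for 2,3-trans cyclic ethers and 2-substituted cyclohexanols. The cyclohexane closes 6-exo-trig through a chair in which the O-1 and C-5 bonds of the trans-disubstituted oxepane are both equatorial, which fixes the angular methyl axial. The enoate takes the equatorial site of this chair, so C-6 gets its hydrogen axial (6S, acetate arm cis to the angular methyl). The samarium-bound oxygen, chelated to the ester carbonyl and much larger than methyl, should stay equatorial while the methyl goes axial despite its 1,3-relation to the angular methyl, giving 7S with the hydroxyl trans to the ester arm. The step needs cyclisation to outrun simple ketone reduction and the ketone, not the saturated ester, to be reduced; the electron-poor acceptor and the gem-disubstituted, ring-constrained tether secure both. No α-heteroatom ketone is present (C-3 is a silyl ether), so reductive C–O cleavage is excluded.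

Step 8
Reactants: 10 hydroxy ester
Product: 11 ethyl 2-[(3S,5aS,6S,7S,9aS)-3-(tert-butyldimethylsilyloxy)-2,2,5a,7-tetramethyl-7-(triethylsilyloxy)decahydro-1-benzoxepin-6-yl]acetate
Conditions: TESOTf, 2,6-lutidine, CH2Cl2, −78 to 0 °C
Reagents that add atoms: triethylsilyl triflate, CC[Si](CC)(CC)OS(=O)(=O)C(F)(F)F
Why: Silyl triflate silylation protects the tertiary hydroxyl so that it can neither form a lactol with the aldehyde of step 9 nor add to the enone of step 12.

Step 9
Reactants: 11 silyl-protected ester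
Product: 12 2-[(3S,5aS,6S,7S,9aS)-3-(tert-butyldimethylsilyloxy)-2,2,5a,7-tetramethyl-7-(triethylsilyloxy)decahydro-1-benzoxepin-6-yl]acetaldehyde
Conditions: DIBAL-H (1.1 equiv), CH2Cl2, −78 °C; Rochelle salt work-up
Reagents that add atoms: none
Why: Partial reduction of the ethyl ester with DIBAL-H at −78 °C stops at the tetrahedral aluminium hemiacetal, which releases the aldehyde on work-up.

Step 10
Reactants: 13 (E)-geranylacetone
Product: 14 4-[(2S,3S)-3-{2-[(2S)-3,3-dimethyloxiran-2-yl]ethyl}-3-methyloxiran-2-yl]butan-2-one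
Conditions: L-fructose-derived Shi ketone (30 mol%), Oxone (excess), K2CO3, Bu4NHSO4, MeCN–DMM/aq. borate buffer, 0 °C
Reagents that add atoms: potassium peroxymonosulfate (Oxone), OOS(=O)(=O)[O-].[K+]
Why: Double Shi epoxidation of both trisubstituted alkenes under catalyst control should give the (S,S)- and (S)-epoxides, which carry the future C-5a/C-9a and C-3 centres of the left half.

Step 11
Reactants: 14 diepoxy ketone; 12 aldehyde
Product: 15 β-hydroxy ketone (aldol adduct, carbinol epimers)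
Conditions: LDA, THF, −78 °C (14); then 12, −78 °C; aq. NH4Cl
Reagents that add atoms: none
Why: Kinetic deprotonation of the methyl ketone at its methyl group and directed aldol addition to the aldehyde form the C–C bond that joins the two halves, and the carbinol configuration is irrelevant.

Step 12
Reactants: 15 β-hydroxy ketone
Product: 17 (E)-enone, via mesylate 16 (not isolated)
Conditions: MsCl, Et3N, CH2Cl2, 0 °C; then DBU, rt
Reagents that add atoms: methanesulfonyl chloride, CS(=O)(=O)Cl (atoms kept only in 16)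
Why: Mesylation of the secondary aldol hydroxyl and E1cB elimination with DBU should give the (E)-enone, and epoxides and silyl ethers tolerate these conditions.

Step 13
Reactants: 17 enone
Product: 18 (Z)-triethylsilyl enol ether
Conditions: Et3SiH, (Ph3P)3RhCl (2 mol%), toluene, 50 °C
Reagents that add atoms: triethylsilane, CC[SiH](CC)CC
Why: Rhodium-catalysed 1,4-hydrosilylation of an enone with a monohydrosilane gives the regiodefined (Z)-silyl enol ether between the carbonyl carbon and the bridge-side carbon, which fixes the site of the next C–C bond.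

Step 14
Reactants: 18 diepoxy silyl enol ether
Product: 19 left-half bicyclic 7-ketone (3-O-TBS)
Conditions: TBSOTf (1.2 equiv), 2,6-di-tert-butyl-4-methylpyridine, CH2Cl2, −78 °C
Reagents that add atoms: tert-butyldimethylsilyl triflate, CC(C)(C)[Si](C)(C)OS(=O)(=O)C(F)(F)F
Why: In this silyl-triflate-initiated epoxide-opening cascade (tandem oxa- and carbacyclisation) the internal epoxide oxygen opens the silyl-activated terminal epoxide at CMe2 to a bicyclic epoxonium ion (oxepane, 7-endo), which the enol ether carbon opens at the tertiary carbon with inversion through a chair (cyclohexanone, 6-endo), so the (E)-derived epoxide gives the trans fusion (5aS,9aS) and the (Z)-enol ether the equatorial C-6 substituent (6S, also the thermodynamic epimer).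

Step 15
Reactants: 19 bicyclic ketone
Product: 20 left-half tertiary alcohol (7R)
Conditions: MeLi, CeCl3, THF, −78 °C
Reagents that add atoms: methyllithium, [Li]C
Why: Organocerium addition to the hindered, enolisable ketone should come from the equatorial direction because the axial angular methyl at C-5a blocks axial attack, giving the axial tertiary alcohol (7R), the epimer of the carbinol made in step 7.

Step 16
Reactants: 20 tris-silyl ether
Product: 21 tetraol
Conditions: TBAF (excess), THF, 50 °C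
Reagents that add atoms: none
Why: Fluoride cleaves the two tert-butyldimethylsilyl ethers and the triethylsilyl ether in one operation.

Step 17
Reactants: 21 tetraol
Product: 22 3,3'-diketone 7,7'-diol
Conditions: Dess–Martin periodinane, NaHCO3, CH2Cl2, rt
Reagents that add atoms: none
Why: Dess–Martin oxidation converts the two secondary alcohols to the 3-ketones while the tertiary alcohols cannot react.

Step 18
Reactants: 22 diketone diol
Product: 23 target diacetate
Conditions: Ac2O, Sc(OTf)3 (5 mol%), MeCN, −20 °C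
Reagents that add atoms: acetic anhydride, CC(=O)OC(C)=O
Why: Scandium triflate-catalysed acylation with acetic anhydride is strong enough to acetylate hindered tertiary alcohols at low temperature without base.

Compound list
1 | neryl acetate, (2Z)-3,7-dimethylocta-2,6-dien-1-yl acetate | CC(C)=CCC/C(C)=C\COC(C)=O | starting material
2 | 2-[(2Z)-3,7-dimethylocta-2,6-dien-1-yl]-4,4,5,5-tetramethyl-1,3,2-dioxaborolane | CC(C)=CCC/C(C)=C\CB1OC(C)(C)C(C)(C)O1 | intermediate
3 | 4-oxopentanal | CC(=O)CCC=O | starting material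
4 | (5S,6S)-6-ethenyl-5-hydroxy-6,10-dimethylundec-9-en-2-one | C=C[C@](C)(CCC=C(C)C)[C@@H](O)CCC(C)=O | intermediate
5 | (5S,6S)-8-[(2S)-3,3-dimethyloxiran-2-yl]-6-ethenyl-5-hydroxy-6-methyloctan-2-one | C=C[C@](C)(CC[C@@H]1OC1(C)C)[C@@H](O)CCC(C)=O | intermediate
6 | 4-[(2S,3S,6S)-6-(tert-butyldimethylsilyloxy)-3-ethenyl-3,7,7-trimethyloxepan-2-yl]butan-2-one | C=C[C@]1(C)CC[C@H](O[Si](C)(C)C(C)(C)C)C(C)(C)O[C@H]1CCC(C)=O | intermediate
7 | 4-[(2S,3R,6S)-6-(tert-butyldimethylsilyloxy)-3,7,7-trimethyl-3-(1,2,4-trioxolan-3-yl)oxepan-2-yl]butan-2-one (trioxolane epimers) | O1COOC1[C@]1(C)CC[C@H](O[Si](C)(C)C(C)(C)C)C(C)(C)O[C@H]1CCC(C)=O | intermediate (not isolated)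
8 | (2S,3R,6S)-6-(tert-butyldimethylsilyloxy)-3,7,7-trimethyl-2-(3-oxobutyl)oxepane-3-carbaldehyde | O=C[C@]1(C)CC[C@H](O[Si](C)(C)C(C)(C)C)C(C)(C)O[C@H]1CCC(C)=O | intermediate
9 | ethyl (2E)-3-[(2S,3S,6S)-6-(tert-butyldimethylsilyloxy)-3,7,7-trimethyl-2-(3-oxobutyl)oxepan-3-yl]prop-2-enoate | CCOC(=O)/C=C/[C@]1(C)CC[C@H](O[Si](C)(C)C(C)(C)C)C(C)(C)O[C@H]1CCC(C)=O | intermediate
10 | ethyl 2-[(3S,5aS,6S,7S,9aS)-3-(tert-butyldimethylsilyloxy)-7-hydroxy-2,2,5a,7-tetramethyldecahydro-1-benzoxepin-6-yl]acetate | CCOC(=O)C[C@H]1[C@]2(C)CC[C@H](O[Si](C)(C)C(C)(C)C)C(C)(C)O[C@H]2CC[C@]1(C)O | intermediate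
11 | ethyl 2-[(3S,5aS,6S,7S,9aS)-3-(tert-butyldimethylsilyloxy)-2,2,5a,7-tetramethyl-7-(triethylsilyloxy)decahydro-1-benzoxepin-6-yl]acetate | CCOC(=O)C[C@H]1[C@]2(C)CC[C@H](O[Si](C)(C)C(C)(C)C)C(C)(C)O[C@H]2CC[C@]1(C)O[Si](CC)(CC)CC | intermediate
12 | 2-[(3S,5aS,6S,7S,9aS)-3-(tert-butyldimethylsilyloxy)-2,2,5a,7-tetramethyl-7-(triethylsilyloxy)decahydro-1-benzoxepin-6-yl]acetaldehyde | O=CC[C@H]1[C@]2(C)CC[C@H](O[Si](C)(C)C(C)(C)C)C(C)(C)O[C@H]2CC[C@]1(C)O[Si](CC)(CC)CC | intermediate
13 | (5E)-6,10-dimethylundeca-5,9-dien-2-one (geranylacetone) | CC(C)=CCC/C(C)=C/CCC(C)=O | starting material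
14 | 4-[(2S,3S)-3-{2-[(2S)-3,3-dimethyloxiran-2-yl]ethyl}-3-methyloxiran-2-yl]butan-2-one | CC(=O)CC[C@@H]1O[C@@]1(C)CC[C@@H]1OC1(C)C | intermediate
15 | 6-[(3S,5aS,6S,7S,9aS)-3-(tert-butyldimethylsilyloxy)-2,2,5a,7-tetramethyl-7-(triethylsilyloxy)decahydro-1-benzoxepin-6-yl]-1-[(2S,3S)-3-{2-[(2S)-3,3-dimethyloxiran-2-yl]ethyl}-3-methyloxiran-2-yl]-5-hydroxyhexan-3-one (C-5 epimers) | O=C(CC(O)C[C@H]1[C@]2(C)CC[C@H](O[Si](C)(C)C(C)(C)C)C(C)(C)O[C@H]2CC[C@]1(C)O[Si](CC)(CC)CC)CC[C@@H]1O[C@@]1(C)CC[C@@H]1OC1(C)C | intermediate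
16 | 5-O-methanesulfonate of 15 | O=C(CC(OS(C)(=O)=O)C[C@H]1[C@]2(C)CC[C@H](O[Si](C)(C)C(C)(C)C)C(C)(C)O[C@H]2CC[C@]1(C)O[Si](CC)(CC)CC)CC[C@@H]1O[C@@]1(C)CC[C@@H]1OC1(C)C | intermediate (not isolated)
17 | (4E)-6-[(3S,5aS,6S,7S,9aS)-3-(tert-butyldimethylsilyloxy)-2,2,5a,7-tetramethyl-7-(triethylsilyloxy)decahydro-1-benzoxepin-6-yl]-1-[(2S,3S)-3-{2-[(2S)-3,3-dimethyloxiran-2-yl]ethyl}-3-methyloxiran-2-yl]hex-4-en-3-one | O=C(/C=C/C[C@H]1[C@]2(C)CC[C@H](O[Si](C)(C)C(C)(C)C)C(C)(C)O[C@H]2CC[C@]1(C)O[Si](CC)(CC)CC)CC[C@@H]1O[C@@]1(C)CC[C@@H]1OC1(C)C | intermediate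
18 | (3Z)-3-(triethylsilyloxy)hex-3-ene analogue of 17 (silyl enol ether, same substituents at C-1 and C-6) | CC[Si](CC)(CC)O/C(=C\CC[C@H]1[C@]2(C)CC[C@H](O[Si](C)(C)C(C)(C)C)C(C)(C)O[C@H]2CC[C@]1(C)O[Si](CC)(CC)CC)CC[C@@H]1O[C@@]1(C)CC[C@@H]1OC1(C)C | intermediate
19 | (3S,5aS,6S,9aS)-3-(tert-butyldimethylsilyloxy)-6-{2-[(3S,5aS,6S,7S,9aS)-3-(tert-butyldimethylsilyloxy)-2,2,5a,7-tetramethyl-7-(triethylsilyloxy)decahydro-1-benzoxepin-6-yl]ethyl}-2,2,5a-trimethyloctahydro-1-benzoxepin-7(2H)-one | O=C1CC[C@@H]2OC(C)(C)[C@@H](O[Si](C)(C)C(C)(C)C)CC[C@@]2(C)[C@@H]1CC[C@H]1[C@]2(C)CC[C@H](O[Si](C)(C)C(C)(C)C)C(C)(C)O[C@H]2CC[C@]1(C)O[Si](CC)(CC)CC | intermediate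
20 | (3S,5aS,6S,7R,9aS)-3-(tert-butyldimethylsilyloxy)-6-{2-[(3S,5aS,6S,7S,9aS)-3-(tert-butyldimethylsilyloxy)-2,2,5a,7-tetramethyl-7-(triethylsilyloxy)decahydro-1-benzoxepin-6-yl]ethyl}-2,2,5a,7-tetramethyldecahydro-1-benzoxepin-7-ol | O[C@]1(C)CC[C@@H]2OC(C)(C)[C@@H](O[Si](C)(C)C(C)(C)C)CC[C@@]2(C)[C@@H]1CC[C@H]1[C@]2(C)CC[C@H](O[Si](C)(C)C(C)(C)C)C(C)(C)O[C@H]2CC[C@]1(C)O[Si](CC)(CC)CC | intermediate
21 | (3S,5aS,6S,7R,9aS)-6-{2-[(3S,5aS,6S,7S,9aS)-3,7-dihydroxy-2,2,5a,7-tetramethyldecahydro-1-benzoxepin-6-yl]ethyl}-2,2,5a,7-tetramethyldecahydro-1-benzoxepine-3,7-diol | O[C@]1(C)CC[C@@H]2OC(C)(C)[C@@H](O)CC[C@@]2(C)[C@@H]1CC[C@H]1[C@]2(C)CC[C@H](O)C(C)(C)O[C@H]2CC[C@]1(C)O | intermediate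
22 | (5aS,6S,7R,9aS)-7-hydroxy-6-{2-[(5aS,6S,7S,9aS)-7-hydroxy-2,2,5a,7-tetramethyl-3-oxodecahydro-1-benzoxepin-6-yl]ethyl}-2,2,5a,7-tetramethyloctahydro-1-benzoxepin-3(2H)-one | O[C@]1(C)CC[C@@H]2OC(C)(C)C(=O)CC[C@@]2(C)[C@@H]1CC[C@H]1[C@]2(C)CCC(=O)C(C)(C)O[C@H]2CC[C@]1(C)O | intermediate
23 | (5aS,6S,7R,9aS)-6-{2-[(5aS,6S,7S,9aS)-7-acetoxy-2,2,5a,7-tetramethyl-3-oxodecahydro-1-benzoxepin-6-yl]ethyl}-2,2,5a,7-tetramethyl-3-oxodecahydro-1-benzoxepin-7-yl acetate | CC(=O)O[C@]1(C)CC[C@@H]2OC(C)(C)C(=O)CC[C@@]2(C)[C@@H]1CC[C@H]1[C@]2(C)CCC(=O)C(C)(C)O[C@H]2CC[C@]1(C)OC(C)=O | target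

Total step count: 18. Longest linear sequence: 17 steps (steps 1–9 and 11–18); step 10 is a one-step branch.

Steps most likely to fail

1. Step 4 (oxepane closure). The hydroxyl may attack the secondary epoxide carbon (6-exo) and give a tetrahydropyran, or the silyl triflate may be diverted by the hemiketal form of the γ-hydroxy ketone. The fallback sets out from 5 and returns at 6.
   - The epoxide is isomerised with Cp2TiCl (Cp2TiCl2, Mn, THF; homolytic C–O cleavage, then β-hydride loss from a methyl group) to the isopropenyl carbinol (5S,6S,9S)-6-ethenyl-5,9-dihydroxy-6,10-dimethylundec-10-en-2-one F1.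
   - The less hindered allylic hydroxyl is silylated (TBSCl, imidazole, DMF) to the 9-O-silyl ether F2.
   - Iodoetherification (NIS, CH2Cl2, 0 °C) closes the oxepane 7-exo-trig at the tertiary carbon, where ring-size and Markovnikov preferences agree, to the 7-(iodomethyl)oxepane F3.
   - Bu3SnH with AIBN (toluene, 80 °C, high tin hydride concentration) removes the iodine and gives 6.

2. Step 14 (epoxide cascade). The acid-labile silyl enol ether may be lost before C–C bond formation, or the two epoxides may be activated without order on this large substrate. The fallback sets out from 12 and returns at 19; it replaces the silyl enol ether by a β-keto ester, whose nucleophilic carbon is fixed by double activation and which survives handling.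
   - Methyl acetoacetate dianion (NaH, then n-BuLi) is alkylated with geranyl bromide to methyl (6E)-7,11-dimethyl-3-oxododeca-6,10-dienoate F4.
   - Shi epoxidation as in step 10 gives the diepoxy β-keto ester F5.
   - Reductive Knoevenagel alkylation of F5 with aldehyde 12 (Hantzsch ester, proline cat., CH2Cl2–EtOH) gives the 2-substituted β-keto ester F6.
   - TBSOTf with 2,6-di-tert-butyl-4-methylpyridine (CH2Cl2, −78 °C) closes both rings with the β-keto ester enol as terminating nucleophile to the bicyclic β-keto ester F7.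
   - Krapcho dealkoxycarbonylation (LiCl, wet DMSO, 140 °C) gives 19 with the C-6 substituent equatorial.

3. Step 18 (double acetylation). The Lewis acid may ionise or eliminate the tertiary carbinols, or acylation of the axial 7R hydroxyl (1,3-diaxial to the angular methyl) may stay incomplete. The fallback sets out from 20 and returns at 23; it acylates the lithium alkoxides before the ketones exist.
   - The tertiary triethylsilyl ether is cleaved selectively (PPTS, MeOH, 0 °C) to the 7,7'-diol 3,3'-bis(silyl ether) F8.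
   - Double deprotonation (n-BuLi, THF, −78 °C) and acetyl chloride give the 7,7'-diacetate F9.
   - HF·pyridine removes both silyl ethers to the 3,3'-diol 7,7'-diacetate F10.
   - Dess–Martin oxidation gives 23.

Further compounds
F1 | step 4 | (5S,6S,9S)-6-ethenyl-5,9-dihydroxy-6,10-dimethylundec-10-en-2-one | C=C[C@](C)(CC[C@H](O)C(C)=C)[C@@H](O)CCC(C)=O
F2 | step 4 | (5S,6S,9S)-9-(tert-butyldimethylsilyloxy)-6-ethenyl-5-hydroxy-6,10-dimethylundec-10-en-2-one | C=C[C@](C)(CC[C@H](O[Si](C)(C)C(C)(C)C)C(C)=C)[C@@H](O)CCC(C)=O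
F3 | step 4 | 4-[(2S,3S,6S)-6-(tert-butyldimethylsilyloxy)-3-ethenyl-7-(iodomethyl)-3,7-dimethyloxepan-2-yl]butan-2-one (C-7 epimers) | C=C[C@]1(C)CC[C@H](O[Si](C)(C)C(C)(C)C)C(C)(CI)O[C@H]1CCC(C)=O
F4 | step 14 | methyl (6E)-7,11-dimethyl-3-oxododeca-6,10-dienoate | COC(=O)CC(=O)CC/C=C(\C)CCC=C(C)C
F5 | step 14 | methyl 5-[(2S,3S)-3-{2-[(2S)-3,3-dimethyloxiran-2-yl]ethyl}-3-methyloxiran-2-yl]-3-oxopentanoate | COC(=O)CC(=O)CC[C@@H]1O[C@@]1(C)CC[C@@H]1OC1(C)C
F6 | step 14 | methyl 2-{2-[(3S,5aS,6S,7S,9aS)-3-(tert-butyldimethylsilyloxy)-2,2,5a,7-tetramethyl-7-(triethylsilyloxy)decahydro-1-benzoxepin-6-yl]ethyl}-5-[(2S,3S)-3-{2-[(2S)-3,3-dimethyloxiran-2-yl]ethyl}-3-methyloxiran-2-yl]-3-oxopentanoate (C-2 epimers) | COC(=O)C(CC[C@H]1[C@]2(C)CC[C@H](O[Si](C)(C)C(C)(C)C)C(C)(C)O[C@H]2CC[C@]1(C)O[Si](CC)(CC)CC)C(=O)CC[C@@H]1O[C@@]1(C)CC[C@@H]1OC1(C)C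
F7 | step 14 | methyl (3S,5aS,9aS)-3-(tert-butyldimethylsilyloxy)-6-{2-[(3S,5aS,6S,7S,9aS)-3-(tert-butyldimethylsilyloxy)-2,2,5a,7-tetramethyl-7-(triethylsilyloxy)decahydro-1-benzoxepin-6-yl]ethyl}-2,2,5a-trimethyl-7-oxodecahydro-1-benzoxepine-6-carboxylate (C-6 configuration open) | O=C1CC[C@@H]2OC(C)(C)[C@@H](O[Si](C)(C)C(C)(C)C)CC[C@@]2(C)C1(C(=O)OC)CC[C@H]1[C@]2(C)CC[C@H](O[Si](C)(C)C(C)(C)C)C(C)(C)O[C@H]2CC[C@]1(C)O[Si](CC)(CC)CC
F8 | step 18 | (3S,5aS,6S,7R,9aS)-3-(tert-butyldimethylsilyloxy)-6-{2-[(3S,5aS,6S,7S,9aS)-3-(tert-butyldimethylsilyloxy)-7-hydroxy-2,2,5a,7-tetramethyldecahydro-1-benzoxepin-6-yl]ethyl}-2,2,5a,7-tetramethyldecahydro-1-benzoxepin-7-ol | O[C@]1(C)CC[C@@H]2OC(C)(C)[C@@H](O[Si](C)(C)C(C)(C)C)CC[C@@]2(C)[C@@H]1CC[C@H]1[C@]2(C)CC[C@H](O[Si](C)(C)C(C)(C)C)C(C)(C)O[C@H]2CC[C@]1(C)O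
F9 | step 18 | 7,7'-diacetate of F8 | CC(=O)O[C@]1(C)CC[C@@H]2OC(C)(C)[C@@H](O[Si](C)(C)C(C)(C)C)CC[C@@]2(C)[C@@H]1CC[C@H]1[C@]2(C)CC[C@H](O[Si](C)(C)C(C)(C)C)C(C)(C)O[C@H]2CC[C@]1(C)OC(C)=O
F10 | step 18 | (3S,5aS,6S,7R,9aS)-6-{2-[(3S,5aS,6S,7S,9aS)-7-acetoxy-3-hydroxy-2,2,5a,7-tetramethyldecahydro-1-benzoxepin-6-yl]ethyl}-3-hydroxy-2,2,5a,7-tetramethyldecahydro-1-benzoxepin-7-yl acetate | CC(=O)O[C@]1(C)CC[C@@H]2OC(C)(C)[C@@H](O)CC[C@@]2(C)[C@@H]1CC[C@H]1[C@]2(C)CC[C@H](O)C(C)(C)O[C@H]2CC[C@]1(C)OC(C)=O
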